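Readings and results are simulated with made-up constants; noise was put on by code.

common to all: G 20 mM
- gamma: D 25 mM; temperature 60 °C; run made earlier
- zeta: D 38 mM; temperature 72 °C; run made earlier
- west: D 50.0 mM; temperature 65 °C; time 8.0 h
- east: D 50.0 mM; at 65 °C until 6.0 h, from then on at 80 °C; time 8.0 h
- south-west: D 50.0 mM; temperature 80 °C; time 8.0 h
- gamma (time / h: E / %, G / %): 1.33: 6.1, 67.5; 3.00: 12.9, 63.9; 6.00: 23.7, 57.1; 10.0: 34.9, 49.7
- zeta (time / h: E / %, G / %): 0.833: 16.7, 57.7; 2.00: 33.8, 46.5; 4.00: 55.2, 32.4; 10.0: 84.2, 12.3

(standard deviation of a reading: 0.3 percentage points)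
* the flask that comes out highest in amount of E, in percent of the G charged, or "all alike" when all lie within 1.5 percentage points (west / east / south-west / all alike)
* E at the end, in percent of the G charged, west
* E at the end, in percent of the G charged, east
* E at the end, in percent of the G charged, south-west

1. I start from the leftover: in both earlier runs E and G fall short of the charge, so some G is held. I call everything not yet E the pool. I take each G that leaves the free state to take one D with it.

2. At the third readings, held G divided by free G and free D reads 0.0205 mM⁻¹ in gamma and 0.0156 mM⁻¹ in zeta.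

3. The logarithm of the pool falls with a pseudo-first-order constant λ. I divide its slope from first to last reading by the held share at the third reading, which gives k, the constant the pool would have if it were wholly held: 0.168 h⁻¹ in gamma and 0.655 h⁻¹ in zeta.

4. Taking logarithms as straight in temperature, at 65 °C k is 0.296 h⁻¹. At the same temperature I reckon 54.6 mM for the even amount H, the free D at which held G equals free G. So, with D now the free D, λ = k·D/(D + H), and E is the pool lost over the time.

5. West has two ends. With D at its whole charge, E reaches 67.8%. With D already down to 30.0 mM, E reaches 56.8%. Free D stays between these, so my reckoning puts west between them.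

6. I join the ends at 40.0 mM, which gives λ = 0.125 h⁻¹ and west 63.3%. The same reckoning at 80 °C gives λ = 0.557 h⁻¹, so east 84.5% and south-west 98.8%.

7. The forecast begins, “The mass balance shows a fast-forming hidden pool”, and says south-west: west 62.5%, east 82.8%, south-west 98%. Each lies below mine.

8. The flasks give west 62.9%, east 81.8% and south-west 97.6%, the highest, as the forecast said.

    G + D ⇌ Q (K = 3.30 L mol⁻¹, k = 4.50 L mol⁻¹ min⁻¹, Ea = 58.0 kJ mol⁻¹, ΔH = −63.0 kJ mol⁻¹)
    G + D ⇌ J (K = 10.0 L mol⁻¹, k = 3.30 L mol⁻¹ min⁻¹, Ea = 52.0 kJ mol⁻¹, ΔH = 7.00 kJ mol⁻¹)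
    G + D → E (k = 0.340 L mol⁻¹ min⁻¹, Ea = 87.0 kJ mol⁻¹)
    Q ⇌ J (k = 0.00930 min⁻¹, Ea = 98.0 kJ mol⁻¹)
    (constants at 80 °C)

In west, the forward turning of G + D into J, taken alone, gives D a half-life of 0.94 h at 2.92 h, shorter than the 3.7 h that the turning into E gives G at 8.00 h. At 8.00 h in west, free D of 34.6 mM and H give a held share of 38.8%, and Q with J hold 38.0% of the pool. For the neighbour of west charged with 50 mM of G, mid-way D is 25.0 mM, so H gives E 52.5%; that flask gives 52.2%.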